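Ring A of the labdane core (C1–C5 and C10, labdane numbering) is cut in a retro-[4+2] sense through C1–C2 and C5–C10. Because C5–C10 is also the bond shared with ring B, one intramolecular Diels–Alder reaction of an acyclic chain closes both rings and sets C5 and C10. The precursor carries a 2-silyloxy diene (C2=C3(OSiEt3)–C4(CH3)=C5) and a 2-substituted acrolein (C1=C10–C20HO) joined by the C6–C9 tether, with the C8=C17 methylene, the complete acetoxy side chain and the single stereocentre C9 already in place. The enol ether left at C3/C4 then builds the quaternary C4, and both activating carbonyl groups are erased in one deoxygenation.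

Key step: step 8

Remark: labdane numbering (C1–C20) is used for the decalins and for the atoms of the open-chain precursors that end up in them.
Assumption: the sense of induction of the chiral diene ligand in step 6 is taken by analogy with related additions; the ligand enantiomer that gives the (6R)-aldehyde 11 is the one meant.

Step 1
Reactants: 1 pent-4-yn-1-ol
Product: 2 4-bromopent-4-en-1-ol
Conditions: Et4N+ HBr2− (from Et4NBr and HBr), CH2Cl2, 40 °C
Reagents that add atoms: tetraethylammonium hydrogen dibromide, CC[N+](CC)(CC)CC.[Br-].Br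
Why: Markovnikov hydrobromination of the terminal alkyne by the hydrogen dibromide anion should give the 2-bromo-1-alkene without touching the alcohol, and no stereocentre is formed.

Step 2
Reactants: 2 4-bromopent-4-en-1-ol
Product: 3 4-bromopent-4-enal
Conditions: TEMPO (cat.), PhI(OAc)2, CH2Cl2, rt
Reagents that add atoms: none
Why: Nitroxyl-catalysed oxidation of the primary alcohol stops at the aldehyde under anhydrous conditions and leaves the vinyl bromide intact.

Step 3
Reactants: 3 4-bromopent-4-enal; 4 3-(triphenyl-λ5-phosphanylidene)butan-2-one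
Product: 5 (3E)-7-bromo-3-methylocta-3,7-dien-2-one
Conditions: toluene, 90 °C
Reagents that add atoms: none
Why: Wittig olefination with a stabilised α-branched keto ylide should give the trisubstituted enone with the E geometry typical of stabilised ylides (acyl group trans to the chain).

Step 4
Reactants: 5 (3E)-7-bromo-3-methylocta-3,7-dien-2-one; 6 bis(pinacolato)diboron
Product: 7 (3E)-3-methyl-7-(4,4,5,5-tetramethyl-1,3,2-dioxaborolan-2-yl)octa-3,7-dien-2-one
Conditions: PdCl2(PPh3)2 (cat.), PPh3, KOPh, toluene, 50 °C
Reagents that add atoms: none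
Why: Miyaura borylation of the alkenyl bromide (oxidative addition to zerovalent palladium, phenoxide-assisted transmetalation with the diboron, reductive elimination) keeps the 1,1-disubstituted alkene in place, and the enone is inert under these conditions.

Step 5
Reactants: 8 geranyl acetate; 9 (E)-but-2-enal
Product: 10 (2E,6E)-3-methyl-8-oxoocta-2,6-dien-1-yl acetate
Conditions: second-generation Hoveyda–Grubbs catalyst (cat.), CH2Cl2, 40 °C
Reagents that add atoms: none
Why: Olefin cross-metathesis should take place at the accessible isopropylidene terminus rather than at the hindered, electron-poorer alkene next to the acetate, and gives the conjugated enal as its thermodynamically preferred E isomer.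

Step 6
Reactants: 10 (2E,6E)-3-methyl-8-oxoocta-2,6-dien-1-yl acetate; 7 (3E)-3-methyl-7-(4,4,5,5-tetramethyl-1,3,2-dioxaborolan-2-yl)octa-3,7-dien-2-one
Product: 11 (2E,6R,10E)-3,11-dimethyl-7-methylidene-12-oxo-6-(2-oxoethyl)trideca-2,10-dien-1-yl acetate
Conditions: [RhCl(C2H4)2]2 (cat.), (R,R)-Ph-bod (chiral diene, cat.), Et3N, dioxane/H2O, 30 °C
Reagents that add atoms: none
Why: In this rhodium-catalysed asymmetric conjugate addition (Hayashi–Miyaura reaction) the alkenylrhodium species adds to the unhindered enal C=C inside the chiral diene pocket, which sets the C6 stereocentre (future C9) as R, while the trisubstituted α-methyl enone is a much poorer acceptor and the mild base spares the acetate.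

Step 7
Reactants: 11 (2E,6R,10E)-3,11-dimethyl-7-methylidene-12-oxo-6-(2-oxoethyl)trideca-2,10-dien-1-yl acetate
Product: 12 (2E,6S,10E)-3,11-dimethyl-7-methylidene-12-oxo-6-(3-oxoprop-1-en-2-yl)trideca-2,10-dien-1-yl acetate
Conditions: Eschenmoser's salt, Et3N, CH2Cl2, rt
Reagents that add atoms: Eschenmoser's salt (N,N-dimethylmethyleneiminium iodide), C=[N+](C)C.[I-]
Why: Mannich reaction of the aldehyde enol with the iminium salt and base-induced loss of dimethylamine (α-methylenation) installs C1 as the terminal methylene of the dienophile without a secondary-amine catalyst that could trigger an enamine Michael addition to the enone, and the C6 stereocentre is untouched (its descriptor changes to S only through the priority rules).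

Step 8
Reactants: 12 (2E,6S,10E)-3,11-dimethyl-7-methylidene-12-oxo-6-(3-oxoprop-1-en-2-yl)trideca-2,10-dien-1-yl acetate
Product: 14 15-acetoxy-3-(triethylsilyloxy)-18-norlabda-3,8(17),13E-trien-20-al, via triethylsilyl dienol ether 13 (not isolated)
Conditions: TESOTf, Et3N, CH2Cl2, −78 °C; then toluene (0.01 M), 60 °C
Reagents that add atoms: triethylsilyl trifluoromethanesulfonate, CC[Si](CC)(CC)OS(=O)(=O)C(F)(F)F
Why: Soft enolisation (O-silylation of the methyl ketone and removal of a proton from its methyl group by Et3N) gives the cross-conjugated 2-silyloxy diene 13, which should undergo a concerted, asynchronous normal-electron-demand intramolecular Diels–Alder reaction with the 2-substituted acrolein, forming C1–C2 and C5–C10 together. The closest known reaction type is the type 1 intramolecular Diels–Alder cyclisation of 1,7,9-decatrienes that carry silyloxy dienes and α-methylene carbonyl dienophiles. Ring A is closed as the new cyclohexene of the [4+2] process, and ring B by the internal C5–C10 bond across the four-carbon tether C6–C9 (fused mode, six-membered). C5 follows from the E geometry of C4=C5 and suprafacial addition, and C10 from the endo position of the formyl group (tether anti), which together give the trans ring fusion; the absolute sense of both is dictated by C9, whose side chain sits pseudo-equatorial in the chair-like tether. The step needs regio-, endo- and π-facial selectivity: the tether and the matched polarisation (nucleophilic C2 of the silyloxy diene, electrophilic C1 of the enal) secure the first, secondary orbital overlap of the formyl group the second and the C9 substituent the third.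

Step 9
Reactants: 14 15-acetoxy-3-(triethylsilyloxy)-18-norlabda-3,8(17),13E-trien-20-al
Product: 15 15-acetoxy-18-hydroxy-3-oxolabda-8(17),13E-dien-20-al
Conditions: aq. CH2O, Yb(OTf)3 (cat.), THF, rt
Reagents that add atoms: formaldehyde, C=O
Why: In this Lewis-acid-catalysed aqueous Mukaiyama aldol reaction of the tetrasubstituted silyl enol ether, formaldehyde should approach C4 from the α face, opposite to the axial C10 formyl group, which gives the quaternary centre with 4α-CH2OH and 4β-CH3.

Step 10
Reactants: 15 15-acetoxy-18-hydroxy-3-oxolabda-8(17),13E-dien-20-al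
Product: 16 bis(p-toluenesulfonylhydrazone) of 15 at C3 and C20
Conditions: TsNHNH2, EtOH, 70 °C
Reagents that add atoms: p-toluenesulfonyl hydrazide, Cc1ccc(cc1)S(=O)(=O)NN
Why: Condensation of the aldehyde and the ketone with the sulfonyl hydrazide gives the bis(tosylhydrazone) under near-neutral conditions, and the quaternary C4 rules out dehydration or epimerisation of the β-hydroxy ketone.

Step 11
Reactants: 16 bis(p-toluenesulfonylhydrazone) of 15 at C3 and C20
Product: 17 15-acetoxylabda-8(17),13E-dien-18-ol
Conditions: catecholborane, CHCl3, 0 °C to rt; then NaOAc·3H2O, reflux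
Reagents that add atoms: none
Why: Tosylhydrazone reduction (hydride transfer from the borane to both C=N bonds, then acetate-induced loss of sulfinate and extrusion of N2 from the diazenes) should turn C3 into CH2 and C20 into CH3 while leaving the acetate, the hydroxyl group, the alkenes and all stereocentres untouched.

Step 12
Reactants: 17 15-acetoxylabda-8(17),13E-dien-18-ol
Product: 18 15-acetoxylabda-8(17),13E-dien-18-oic acid
Conditions: AZADO (2-azaadamantane N-oxyl, cat.), PhI(OAc)2, MeCN/aq. pH 7 buffer, rt
Reagents that add atoms: water, O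
Why: Oxoammonium (nitroxyl) oxidation takes the neopentyl primary alcohol to the aldehyde and, through its hydrate, on to the carboxylic acid, while the alkenes and the allylic acetate are inert to the hypervalent iodine oxidant.

Compound list
1 | pent-4-yn-1-ol | C#CCCCO | starting material
2 | 4-bromopent-4-en-1-ol | C=C(Br)CCCO | intermediate
3 | 4-bromopent-4-enal | C=C(Br)CCC=O | intermediate
4 | 3-(triphenyl-λ5-phosphanylidene)butan-2-one | CC(=O)C(C)=P(c1ccccc1)(c1ccccc1)c1ccccc1 | starting material
5 | (3E)-7-bromo-3-methylocta-3,7-dien-2-one | CC(=O)/C(C)=C/CCC(Br)=C | intermediate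
6 | bis(pinacolato)diboron | CC1(C)OB(OC1(C)C)B1OC(C)(C)C(C)(C)O1 | starting material
7 | (3E)-3-methyl-7-(4,4,5,5-tetramethyl-1,3,2-dioxaborolan-2-yl)octa-3,7-dien-2-one | CC(=O)/C(C)=C/CCC(=C)B1OC(C)(C)C(C)(C)O1 | intermediate
8 | geranyl acetate, (2E)-3,7-dimethylocta-2,6-dien-1-yl acetate | CC(C)=CCC/C(C)=C/COC(C)=O | starting material
9 | (E)-but-2-enal (crotonaldehyde) | C/C=C/C=O | starting material
10 | (2E,6E)-3-methyl-8-oxoocta-2,6-dien-1-yl acetate | CC(=O)OC/C=C(C)/CC/C=C/C=O | intermediate
11 | (2E,6R,10E)-3,11-dimethyl-7-methylidene-12-oxo-6-(2-oxoethyl)trideca-2,10-dien-1-yl acetate | O=CC[C@H](C(=C)CC/C=C(C)/C(C)=O)CC/C(C)=C/COC(C)=O | intermediate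
12 | (2E,6S,10E)-3,11-dimethyl-7-methylidene-12-oxo-6-(3-oxoprop-1-en-2-yl)trideca-2,10-dien-1-yl acetate | O=CC(=C)[C@H](C(=C)CC/C=C(C)/C(C)=O)CC/C(C)=C/COC(C)=O | intermediate
13 | (2E,6S,10E)-3,11-dimethyl-7-methylidene-6-(3-oxoprop-1-en-2-yl)-12-(triethylsilyloxy)trideca-2,10,12-trien-1-yl acetate (triethylsilyl dienol ether of 12) | O=CC(=C)[C@H](C(=C)CC/C=C(C)/C(=C)O[Si](CC)(CC)CC)CC/C(C)=C/COC(C)=O | intermediate
14 | 15-acetoxy-3-(triethylsilyloxy)-18-norlabda-3,8(17),13E-trien-20-al (trans-decalin; 5α-H, 9α-H, 10β-CHO, C3=C4 silyl enol ether with 4-CH3) | C=C1CC[C@@H]2[C@](C=O)(CCC(O[Si](CC)(CC)CC)=C2C)[C@H]1CC/C(C)=C/COC(C)=O | intermediate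
15 | 15-acetoxy-18-hydroxy-3-oxolabda-8(17),13E-dien-20-al (4α-CH2OH, 4β-CH3, 10β-CHO) | C=C1CC[C@@H]2[C@](C=O)(CCC(=O)[C@@]2(C)CO)[C@H]1CC/C(C)=C/COC(C)=O | intermediate
16 | bis(p-toluenesulfonylhydrazone) of 15 at C3 and C20 (C=N geometry not specified) | C=C1CC[C@@H]2[C@](C=NNS(=O)(=O)c3ccc(C)cc3)(CCC(=NNS(=O)(=O)c3ccc(C)cc3)[C@@]2(C)CO)[C@H]1CC/C(C)=C/COC(C)=O | intermediate
17 | 15-acetoxylabda-8(17),13E-dien-18-ol (4α-CH2OH) | C=C1CC[C@@H]2[C@](C)(CCC[C@@]2(C)CO)[C@H]1CC/C(C)=C/COC(C)=O | intermediate
18 | 15-acetoxylabda-8(17),13E-dien-18-oic acid, (1R,4aR,5S,8aR)-5-[(3E)-5-acetoxy-3-methylpent-3-en-1-yl]-1,4a-dimethyl-6-methylidenedecahydronaphthalene-1-carboxylic acid | C=C1CC[C@@H]2[C@](C)(CCC[C@@]2(C)C(=O)O)[C@H]1CC/C(C)=C/COC(C)=O | target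

Total step count: 12. Longest linear sequence: 11 steps (steps 1–4, then 6–12); step 5 is a one-step side branch.

Steps most likely to fail

Step 8. The silyl triflate and amine may consume the 2-substituted acrolein by conjugate addition or oligomerisation before the diene is in place. The cycloaddition may also proceed without enough endo or facial control, giving cis-fused adducts or adducts mismatched with C9. The fallback sets out from 12 and comes back at 14. An amine salt (pyrrolidinium acetate, or a chiral primary amine salt that adds catalyst control; CHCl3, rt to 40 °C) would convert the methyl enone into a cross-conjugated 2-aminodiene. This closes the same two bonds by an amine-catalysed formal [4+2] (double Michael) pathway and, after hydrolysis of the enamine, should give the keto aldehyde 15-acetoxy-3-oxo-18-norlabda-8(17),13E-dien-20-al F1. Equilibrating silylation (TESCl, NaI, Et3N, MeCN) towards the tetrasubstituted C3=C4 enol ether then returns to 14.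

Step 6. The alkenylrhodium species may add 1,2 to the aldehyde, the hindered 1,1-disubstituted alkenylboronate may protodeboronate, or enantiofacial discrimination on an enal may be weak. The fallback sets out from 8 and 7 and comes back at 11. Cross-metathesis of 8 with tert-butyl acrylate would give tert-butyl (2E,6E)-8-acetoxy-6-methylocta-2,6-dienoate F2. Rhodium/BINAP-catalysed 1,4-addition of 7 to this enoate ([Rh(acac)(C2H4)2], BINAP, dioxane/H2O), an acceptor class with no competing carbonyl addition, would give the tert-butyl ester F3. TMSOTf/2,6-lutidine and aqueous work-up would free the acid F4. Mixed-anhydride formation (i-BuOCOCl, N-methylmorpholine) followed by NaBH4/CeCl3·7H2O would reduce the acid and the enone carbonyl to the diol F5 while sparing the acetate. Dess–Martin periodinane would reoxidise both alcohols and deliver 11.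

Step 11. Hydride transfer to the neopentyl C3 hydrazone may be incomplete, or the C3 tosylhydrazone may eliminate to a C2=C3 alkene instead of being reduced. The fallback sets out from 15 and comes back at 17. Thioacetalisation of both carbonyl groups (ethane-1,2-dithiol, Zn(OTf)2, CH2Cl2) would give the bis(1,3-dithiolane) F6. Radical desulfurisation (Bu3SnH, AIBN, toluene, reflux) should then give 17 without touching the alkenes or the acetate.

Further compounds
F1 | step 8 | 15-acetoxy-3-oxo-18-norlabda-8(17),13E-dien-20-al (C4 epimers) | C=C1CC[C@@H]2[C@](C=O)(CCC(=O)C2C)[C@H]1CC/C(C)=C/COC(C)=O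
F2 | step 6 | tert-butyl (2E,6E)-8-acetoxy-6-methylocta-2,6-dienoate | CC(=O)OC/C=C(C)/CC/C=C/C(=O)OC(C)(C)C
F3 | step 6 | tert-butyl (3R,7E)-3-[(3E)-5-acetoxy-3-methylpent-3-en-1-yl]-8-methyl-4-methylidene-9-oxodec-7-enoate | CC(C)(C)OC(=O)C[C@H](C(=C)CC/C=C(C)/C(C)=O)CC/C(C)=C/COC(C)=O
F4 | step 6 | (3R,7E)-3-[(3E)-5-acetoxy-3-methylpent-3-en-1-yl]-8-methyl-4-methylidene-9-oxodec-7-enoic acid | OC(=O)C[C@H](C(=C)CC/C=C(C)/C(C)=O)CC/C(C)=C/COC(C)=O
F5 | step 6 | (2E,6R,10E)-12-hydroxy-6-(2-hydroxyethyl)-3,11-dimethyl-7-methylidenetrideca-2,10-dien-1-yl acetate (C12 epimers) | OCC[C@H](C(=C)CC/C=C(C)/C(C)O)CC/C(C)=C/COC(C)=O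
F6 | step 11 | bis(1,3-dithiolane) of 15 at C3 and C20 | C=C1CC[C@@H]2[C@](C3SCCS3)(CCC3(SCCS3)[C@@]2(C)CO)[C@H]1CC/C(C)=C/COC(C)=O
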